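**Open question.** The south-west flask turns Q into X over catalyst Z. I was asked what X stands at 8.0 d, and which remedy then gains most.

| flask | Q | Z | temperature | remark | time |
|---|---|---|---|---|---|
| south-west | 0.80 M | 80 mM | 80 °C | the very flask that is asked about, followed so far |  |
| south-east | 0.80 M | 54 mM | 86 °C | run made earlier |  |
| flask | 0.80 M | 80 mM | 80 °C |  | 8.0 d |

- south-west (time / d: X / %, Q / %): 1.04: 35.5, 43.9; 2.00: 38.2, 23.9; 3.00: 36.9, 15.3; 4.00: 35.2, 12.0; 5.00: 34.3, 10.5; 6.00: 33.0, 9.6
- south-east (time / h: X / %, Q / %): 8.00: 33.1, 61.3; 15.0: 43.3, 43.4; 25.0: 47.7, 30.3; 30.0: 48.3, 26.9; 40.0: 48.0, 23.4; 48.0: 47.9, 21.1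

(readings scatter by 0.3 percentage points)

- X, in percent of the Q first charged, at 8.0 d
- the remedy with the largest gain of X, or "none" below 2 percentage points (teal / violet / grey / amber / none)
- X present, with what was taken out counted in, in percent of the Q first charged, after teal
- X present, with what was taken out counted in, in percent of the Q first charged, after amber

- teal: at 8.0 d add Z, 100% of the amount charged, then wait 15 d
- violet: at 8.0 d raise the temperature by 20 K, then wait 15 d
- grey: at 8.0 d take out 90% of the X then present, then wait 15 d
- amber: change nothing and wait 15 d more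

- removed X is counted in
- the numbers in the tables scatter with a standard deviation of 0.3 percentage points
- additions bring no volume worth counting

**Free share.** In the south-west run, Q/(Q+X) fell from 55.3% to 25.4% within 2.96 d, short against the wait of 15 d. It then reached 22.5% at 6.00 d. I called this free share s and treated Q ⇌ X as a quasi-equilibrium. If a share f of X is removed, and the pair Q+X loses nothing else and returns to s, the gain is f·X·s.

**My bracket.** For the upper bound on the gain from grey, I let the whole 9.6% of Q at the last reading turn into X. For the lower bound, I supposed that X kept falling at its last pace to 30.4%, which also bracketed "now" under 33.0%. I supposed too that s dropped once more to 19.6%, and on these two suppositions f·X·s gave grey 5.4 percentage points. Tightening, with X and s held at their last readings, gives 6.7 points as the upper end. I committed to grey.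

**The forecast.** It gave 31.8% for now, inside my bracket, with 11% after teal and 31% after amber. For grey it expected “a gain near 1”, so its best was none. My lower bound stood above the 2 points line.

**Flask result.** The flask gave 32.4%, and grey gained 7.8 points, more than my tightened end. That gain stayed below the outer bound. Amber ended at 32.5%, teal at 9.65%, and violet changed X by −9.5 points.

    Q ⇌ X (K = 3.90, k = 9.70 × 10⁻⁶ s⁻¹, Ea = 113 kJ mol⁻¹, ΔH = −68.0 kJ mol⁻¹)
    X + Z ⇌ G + Z, rate k2*[Z]*[X] forward; the back reaction follows from the equilibrium constant (K = 0.0870, k = 7.10 × 10⁻⁶ L mol⁻¹ s⁻¹, Ea = 92.0 kJ mol⁻¹, ΔH = −29.0 kJ mol⁻¹)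
    Z + X → Z + J (k = 1.40 × 10⁻⁴ L mol⁻¹ s⁻¹, Ea = 69.0 kJ mol⁻¹)
    G ⇌ Q (k = 1.50 × 10⁻⁶ s⁻¹, Ea = 115 kJ mol⁻¹)
    Z → E (k = 6.10 × 10⁻⁶ s⁻¹, Ea = 124 kJ mol⁻¹)
    (constants at 80 °C)

Q and X relax towards each other with a half-life of 0.658 d by their step alone, short against 8.0 d, and at that time the flask's s was 21.0%, for which f·X·s gives 6.1 points. A neighbour flask, charged with 0.20 M of Z, held 13.2% X and 3.72% Q at 8.0 d, an s of 22.0%.

The readings were generated by integration with made-up constants, and the scatter is random.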